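**Retrosynthetic overview**

- The target, robinetinidol-(4α→6)-gallocatechin, comes from global hydrogenolysis of a perbenzylated dimer that carries a bromine block at C8 of the lower unit; the C3–OH of the upper unit comes from a C3–CHO group by Baeyer–Villiger excision of one carbon with retention.
- Ring C of the upper unit (O1, C2, C3, C4, C4a, C8a) is disconnected at O1–C2 and C3–C4: the 2,4-diarylchroman-3-carbaldehyde arises from an ortho-hydroxybenzhydrol and (E)-3,4,5-tris(benzyloxy)cinnamaldehyde in one aminocatalytic domino (oxa-Michael addition, then ring closure by the enamine carbon C3 onto C4).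
- Enabling feature: C4 is a doubly benzylic carbon, para to O7 on ring A of the upper unit and ortho/ortho/para to O5, O7 and O1 of ring A of the lower unit, so it is a latent, strongly stabilised benzhydrylium (quinone-methide-type) electrophile; O1–C2–C3–CHO is a β-aryloxy aldehyde, the retron of an oxa-Michael addition that turns C3 into an enamine nucleophile.
- The benzhydrol comes from the C6-aryllithium of C8-bromo-blocked hexa-O-benzyl-(+)-gallocatechin and 4-(benzyloxy)-2-hydroxybenzaldehyde; the enal comes from Wittig homologation of 3,4,5-tris(benzyloxy)benzaldehyde.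
- Ring order: rings A, B and C of the lower unit come intact from (+)-gallocatechin, rings A and B of the upper unit are bought as arenes, and ring C of the upper unit is the only ring formed.

Key step: step 7

Remark: (+)-gallocatechin, 4-(benzyloxy)-2-hydroxybenzaldehyde and 3,4,5-tris(benzyloxy)benzaldehyde are taken as commercial, and the sense of induction of the amine catalyst is assigned from the steric-shielding model of its (E)-iminium ion.

**Route**

Step 1
Reactants: 1 (+)-gallocatechin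
Product: 2 5,7,3',4',5'-penta-O-benzyl-(+)-gallocatechin [(2R,3S)-5,7-bis(benzyloxy)-2-(3,4,5-tris(benzyloxy)phenyl)chroman-3-ol]
Conditions: BnBr, K2CO3, DMF, rt, argon
Reagents that add atoms: benzyl bromide, BrCc1ccccc1
Why: Williamson etherification under a weak base should alkylate the five phenolic hydroxyls only and leave the secondary C3 hydroxyl and both stereocentres untouched.

Step 2
Reactants: 2 5,7,3',4',5'-penta-O-benzyl-(+)-gallocatechin
Product: 3 hexa-O-benzyl-(+)-gallocatechin [(2R,3S)-3,5,7-tris(benzyloxy)-2-(3,4,5-tris(benzyloxy)phenyl)chroman]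
Conditions: NaH, BnBr, DMF, 0 °C → rt
Reagents that add atoms: benzyl bromide, BrCc1ccccc1
Why: Williamson etherification of the C3 alkoxide removes the last acidic proton so that the later halogen–lithium exchange meets none, with C2 and C3 unaffected.

Step 3
Reactants: 3 hexa-O-benzyl-(+)-gallocatechin
Product: 4 8-bromo-hexa-O-benzyl-(+)-gallocatechin [(2R,3S)-3,5,7-tris(benzyloxy)-8-bromo-2-(3,4,5-tris(benzyloxy)phenyl)chroman]
Conditions: NBS (1.0 equiv), CH2Cl2, −78 → 0 °C
Reagents that add atoms: N-bromosuccinimide, BrN1C(=O)CCC1=O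
Why: Electrophilic aromatic bromination of the phloroglucinol-type ring A should take place at C8, the more accessible of its two free positions, which blocks C8 and leaves C6 as the only nucleophilic site.

Step 4
Reactants: 4 8-bromo-hexa-O-benzyl-(+)-gallocatechin
Product: 5 8-bromo-6-iodo-hexa-O-benzyl-(+)-gallocatechin [(2R,3S)-3,5,7-tris(benzyloxy)-8-bromo-6-iodo-2-(3,4,5-tris(benzyloxy)phenyl)chroman]
Conditions: NIS, CF3CO2H (cat.), MeCN/CH2Cl2, 0 °C → rt
Reagents that add atoms: N-iodosuccinimide, IN1C(=O)CCC1=O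
Why: Electrophilic aromatic iodination can only occur at C6, the last free position of the trioxygenated ring A, and installs a halogen that exchanges with lithium much faster than bromine.

Step 5
Reactants: 5 8-bromo-6-iodo-hexa-O-benzyl-(+)-gallocatechin; 6 4-(benzyloxy)-2-hydroxybenzaldehyde
Product: 9 [4-(benzyloxy)-2-hydroxyphenyl][(2R,3S)-3,5,7-tris(benzyloxy)-8-bromo-2-(3,4,5-tris(benzyloxy)phenyl)chroman-6-yl]methanol (both carbinol epimers), via C6-aryllithium 7 (not isolated), via sodium phenoxide 8 (not isolated)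
Conditions: 6, NaH, THF, 0 °C (gives 8); separately 5, n-BuLi, THF, −78 °C (gives 7); 8 added to 7, −78 → 0 °C; H2O, NaH2PO4 to pH 7
Reagents that add atoms: none
Why: Iodine–lithium exchange is far faster than bromine–lithium exchange at −78 °C, so the C6 aryllithium should form selectively and undergo 1,2-addition to the formyl group of the phenoxide-masked salicylaldehyde; the new carbinol centre forms as a mixture, which does not matter because it is ionised in step 7.

Step 6
Reactants: 10 3,4,5-tris(benzyloxy)benzaldehyde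
Product: 11 (E)-3-[3,4,5-tris(benzyloxy)phenyl]prop-2-enal
Conditions: Ph3P=CHCHO, toluene, 80 °C
Reagents that add atoms: (triphenylphosphoranylidene)acetaldehyde, O=CC=P(c1ccccc1)(c1ccccc1)c1ccccc1
Why: Wittig olefination with the stabilised formylmethylene ylide should give the (E)-enal.

Step 7
Reactants: 9 ortho-hydroxybenzhydrol (both carbinol epimers); 11 (E)-3-[3,4,5-tris(benzyloxy)phenyl]prop-2-enal
Product: 13 (2S,3S,4S)-7-(benzyloxy)-4-[(2R,3S)-3,5,7-tris(benzyloxy)-8-bromo-2-(3,4,5-tris(benzyloxy)phenyl)chroman-6-yl]-2-[3,4,5-tris(benzyloxy)phenyl]chroman-3-carbaldehyde (2,3-trans-3,4-trans), via oxa-Michael enamine 12 (not isolated)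
Conditions: (S)-α,α-diphenylprolinol trimethylsilyl ether (20 mol %), 2-nitrobenzoic acid (20 mol %), toluene, 0 °C → rt
Reagents that add atoms: none
Why: Proposed new method: the amine and enal 11 form an iminium ion, the phenolic oxygen of 9 adds to its β-carbon (future C2) in an oxa-Michael step, and the α-carbon of the resulting enamine 12 (future C3) attacks the benzhydrylium/ortho-quinone-methide carbon (future C4) that the acid co-catalyst releases from the carbinol, after which hydrolysis of the iminium ion frees 13 and the amine. The closest known reaction types are the aminocatalytic oxa-Michael/aldol condensation of salicylaldehydes with enals, the oxa-Michael/1,6-addition of ortho-hydroxyphenyl para-quinone methides and the SN1-type enamine α-alkylation of aldehydes with benzhydrols; their combination on an ortho-hydroxybenzhydrol is the new element. Ring C closes through the C3–C4 bond in a 6-endo-trig mode at the cationic C4=C4a unit, with the enamine double bond exocyclic. C2 is set by the catalyst, whose diphenyl(trimethylsilyloxy)methyl group shields one face of the (E)-iminium ion; C4 is set by C2 through a chair-like transition state in which the ring B aryl group and the lower-unit aryl group (anti to O1 on the cation) are both equatorial, giving the 2,4-cis relation; C3, α to the formyl group, should equilibrate by enamine/enol exchange to the equatorial position trans to both neighbours. The step needs ionisation at C4 only and O1–C2 bond formation before C–C bond formation: the benzyloxy group para to C4 on ring A of the upper unit and the ortho, ortho, para oxygen pattern of ring A of the lower unit make C4 the one carbon that ionises under a carboxylic acid, and the carbon nucleophile at C3 does not exist until the oxa-Michael addition has tethered it, so the C–C bond can only form as the ring closure. Because C4 cannot epimerise once formed, any later retro-oxa-Michael reclosure at C2 or enolisation at C3 should only return material to the all-equatorial isomer.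

Step 8
Reactants: 13 2,3-trans-3,4-trans chroman-3-carbaldehyde
Product: 15 (2R,3S,4S)-7-(benzyloxy)-4-[(2R,3S)-3,5,7-tris(benzyloxy)-8-bromo-2-(3,4,5-tris(benzyloxy)phenyl)chroman-6-yl]-2-[3,4,5-tris(benzyloxy)phenyl]chroman-3-ol, via C3 formate 14 (not isolated)
Conditions: mCPBA, CH2Cl2, 0 °C → rt; aq. Na2S2O3/NaHCO3 wash; then K2CO3 (cat.), MeOH/THF, 0 °C
Reagents that add atoms: 3-chloroperoxybenzoic acid, OOC(=O)c1cccc(Cl)c1
Why: In the Baeyer–Villiger oxidation of an α-branched aldehyde the secondary carbon C3 should migrate to oxygen in preference to hydrogen and with retention, so the formyl carbon is excised and the C3–O bond ends up equatorial and trans to both aryl-bearing neighbours, and mild methanolysis then cleaves the formate.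

Step 9
Reactants: 15 perbenzylated 8-bromo dimer with free C3 hydroxyl
Product: 16 robinetinidol-(4α→6)-gallocatechin (target)
Conditions: H2 (1 atm), Pd(OH)2/C, Et3N, THF/MeOH/H2O, rt
Reagents that add atoms: none
Why: Catalytic hydrogenolysis should cleave the ten benzyl ethers and the aryl C–Br bond (HBr being taken up by Et3N) without touching the doubly benzylic C4–C6 interflavan bond or any stereocentre.

**Compound list**

1 | (+)-gallocatechin, (2R,3S) | c1c(O)cc2c(c1O)C[C@H](O)[C@@H](c1cc(O)c(O)c(O)c1)O2 | starting material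
2 | 5,7,3',4',5'-penta-O-benzyl-(+)-gallocatechin | c1c(OCc3ccccc3)cc2c(c1OCc3ccccc3)C[C@H](O)[C@@H](c1cc(OCc3ccccc3)c(OCc3ccccc3)c(OCc3ccccc3)c1)O2 | intermediate
3 | hexa-O-benzyl-(+)-gallocatechin | c1c(OCc3ccccc3)cc2c(c1OCc3ccccc3)C[C@H](OCc3ccccc3)[C@@H](c1cc(OCc3ccccc3)c(OCc3ccccc3)c(OCc3ccccc3)c1)O2 | intermediate
4 | 8-bromo-hexa-O-benzyl-(+)-gallocatechin | c1c(OCc3ccccc3)c(Br)c2c(c1OCc3ccccc3)C[C@H](OCc3ccccc3)[C@@H](c1cc(OCc3ccccc3)c(OCc3ccccc3)c(OCc3ccccc3)c1)O2 | intermediate
5 | 8-bromo-6-iodo-hexa-O-benzyl-(+)-gallocatechin | Ic1c(OCc3ccccc3)c(Br)c2c(c1OCc3ccccc3)C[C@H](OCc3ccccc3)[C@@H](c1cc(OCc3ccccc3)c(OCc3ccccc3)c(OCc3ccccc3)c1)O2 | intermediate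
6 | 4-(benzyloxy)-2-hydroxybenzaldehyde | O=Cc1ccc(OCc2ccccc2)cc1O | starting material
7 | C6-aryllithium of 8-bromo-hexa-O-benzyl-(+)-gallocatechin | [Li]c1c(OCc3ccccc3)c(Br)c2c(c1OCc3ccccc3)C[C@H](OCc3ccccc3)[C@@H](c1cc(OCc3ccccc3)c(OCc3ccccc3)c(OCc3ccccc3)c1)O2 | intermediate (not isolated)
8 | sodium 5-(benzyloxy)-2-formylphenoxide | [Na+].[O-]c1cc(OCc2ccccc2)ccc1C=O | intermediate (not isolated)
9 | [4-(benzyloxy)-2-hydroxyphenyl][(2R,3S)-3,5,7-tris(benzyloxy)-8-bromo-2-(3,4,5-tris(benzyloxy)phenyl)chroman-6-yl]methanol, both carbinol epimers | OC(c1ccc(OCc3ccccc3)cc1O)c1c(OCc3ccccc3)c(Br)c2c(c1OCc3ccccc3)C[C@H](OCc3ccccc3)[C@@H](c1cc(OCc3ccccc3)c(OCc3ccccc3)c(OCc3ccccc3)c1)O2 | intermediate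
10 | 3,4,5-tris(benzyloxy)benzaldehyde | O=Cc1cc(OCc2ccccc2)c(OCc2ccccc2)c(OCc2ccccc2)c1 | starting material
11 | (E)-3-[3,4,5-tris(benzyloxy)phenyl]prop-2-enal | O=C/C=C/c1cc(OCc2ccccc2)c(OCc2ccccc2)c(OCc2ccccc2)c1 | intermediate
12 | (E)-enamine of the (S)-configured catalyst with the oxa-Michael adduct of 9 and 11 (C2 set, benzhydrol still present) | C[Si](C)(C)OC(c1ccccc1)(c1ccccc1)[C@@H]1CCCN1/C=C/[C@H](Oc1cc(OCc3ccccc3)ccc1C(O)c1c(OCc3ccccc3)c(Br)c2c(c1OCc3ccccc3)C[C@H](OCc3ccccc3)[C@@H](c1cc(OCc3ccccc3)c(OCc3ccccc3)c(OCc3ccccc3)c1)O2)c1cc(OCc3ccccc3)c(OCc3ccccc3)c(OCc3ccccc3)c1 | intermediate (not isolated)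
13 | (2S,3S,4S)-7-(benzyloxy)-4-[(2R,3S)-3,5,7-tris(benzyloxy)-8-bromo-2-(3,4,5-tris(benzyloxy)phenyl)chroman-6-yl]-2-[3,4,5-tris(benzyloxy)phenyl]chroman-3-carbaldehyde | O(Cc3ccccc3)c1ccc2c(c1)O[C@H](c1cc(OCc3ccccc3)c(OCc3ccccc3)c(OCc3ccccc3)c1)[C@@H](C=O)[C@@H]2c1c(OCc3ccccc3)c(Br)c2c(c1OCc3ccccc3)C[C@H](OCc3ccccc3)[C@@H](c1cc(OCc3ccccc3)c(OCc3ccccc3)c(OCc3ccccc3)c1)O2 | intermediate
14 | (2R,3S,4S)-chroman-3-yl formate corresponding to 13 | O(Cc3ccccc3)c1ccc2c(c1)O[C@H](c1cc(OCc3ccccc3)c(OCc3ccccc3)c(OCc3ccccc3)c1)[C@@H](OC=O)[C@@H]2c1c(OCc3ccccc3)c(Br)c2c(c1OCc3ccccc3)C[C@H](OCc3ccccc3)[C@@H](c1cc(OCc3ccccc3)c(OCc3ccccc3)c(OCc3ccccc3)c1)O2 | intermediate (not isolated)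
15 | (2R,3S,4S)-7-(benzyloxy)-4-[(2R,3S)-3,5,7-tris(benzyloxy)-8-bromo-2-(3,4,5-tris(benzyloxy)phenyl)chroman-6-yl]-2-[3,4,5-tris(benzyloxy)phenyl]chroman-3-ol | O(Cc3ccccc3)c1ccc2c(c1)O[C@H](c1cc(OCc3ccccc3)c(OCc3ccccc3)c(OCc3ccccc3)c1)[C@@H](O)[C@@H]2c1c(OCc3ccccc3)c(Br)c2c(c1OCc3ccccc3)C[C@H](OCc3ccccc3)[C@@H](c1cc(OCc3ccccc3)c(OCc3ccccc3)c(OCc3ccccc3)c1)O2 | intermediate
16 | robinetinidol-(4α→6)-gallocatechin, upper unit (2R,3S,4S), lower unit (2R,3S) | Oc1ccc2c(c1)O[C@H](c1cc(O)c(O)c(O)c1)[C@@H](O)[C@@H]2c1c(O)cc2c(c1O)C[C@H](O)[C@@H](c1cc(O)c(O)c(O)c1)O2 | target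

**Step count and risks**

Total step count: 9. Longest linear sequence: 8 steps (steps 1–5 and 7–9).

Steps most likely to fail:

1. Step 7 (proposed new method). What may go wrong: self-condensation of the ionised benzhydrol or capture of the cation by the amine catalyst before the oxa-Michael addition, and insufficient relay of configuration from C2 to C4. The fallback uses known reactions only, sets out from 9 and 11 and returns to the route at 15. The benzhydrol 9 would be oxidised (MnO2, CH2Cl2) to the 2-hydroxybenzophenone F1 and methylenated by Wittig reaction (Ph3PCH3Br, KOtBu, THF) to the 1,1-diarylethene phenol F2. In parallel the enal 11 would be reduced under Luche conditions (NaBH4, CeCl3·7H2O, MeOH) to the cinnamyl alcohol F3 and acylated (methyl chloroformate, pyridine) to the allylic methyl carbonate F4. Iridium-catalysed asymmetric allylic etherification of the lithium phenoxide of F2 with F4 ([Ir(cod)Cl]2, O,O'-(1,1'-binaphthyl-2,2'-diyl)-N,N-bis(1-phenylethyl)phosphoramidite, THF) would give the branched aryl 1-arylallyl ether F5, using the ligand enantiomer that gives the (S)-configured ether, which has the same spatial arrangement at C2 as 13. Ring-closing metathesis (second-generation Grubbs catalyst, toluene, 80 °C) would then close ring C through the C3=C4 double bond to the flav-3-ene F6. Hydroboration–oxidation (BH3·SMe2, THF; then H2O2, NaOH) should add boron to C3 and hydrogen to the doubly benzylic C4 on the face anti to the C2 aryl group, which gives the 2,3-trans-3,4-trans alcohol 15.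

2. Step 8. What may go wrong: hydrogen instead of carbon migration in the Criegee adduct (oxidation to the carboxylic acid) and electrophilic oxidation of the electron-rich benzyloxy arenes by the peracid. The fallback sets out from 13 and returns at 15. Addition of MeMgBr (THF, −78 °C) would give the secondary carbinol F7, and oxidation with Dess–Martin periodinane the methyl ketone F8. Baeyer–Villiger oxidation of F8 (mCPBA, NaHCO3, CH2Cl2), in which the secondary C3 migrates in preference to methyl and with retention, would give the acetate F9. Methanolysis (K2CO3, MeOH) would then give 15.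

3. Step 5. What may go wrong: slow addition of the hindered, doubly ortho-substituted aryllithium to the deactivated phenoxide-aldehyde, competing proton transfer from a benzylic ether position, and acid-triggered dehydration of the product during isolation. The fallback reverses the polarity of the two partners, sets out from 4 and returns at 9. Vilsmeier–Haack formylation of 4 (POCl3, DMF) at the only free ring A position would give the 6-carbaldehyde F10. Ortho-selective hydroxyalkylation of bromomagnesium 3-(benzyloxy)phenoxide (from commercial 3-(benzyloxy)phenol and EtMgBr, toluene) with F10 would then give 9 directly; the chelated six-membered transition state should direct attack to the phenol position ortho to the oxygen and para to the benzyloxy group.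

**Further compounds**

F1 | step 7 | [4-(benzyloxy)-2-hydroxyphenyl][(2R,3S)-3,5,7-tris(benzyloxy)-8-bromo-2-(3,4,5-tris(benzyloxy)phenyl)chroman-6-yl]methanone | O=C(c1ccc(OCc3ccccc3)cc1O)c1c(OCc3ccccc3)c(Br)c2c(c1OCc3ccccc3)C[C@H](OCc3ccccc3)[C@@H](c1cc(OCc3ccccc3)c(OCc3ccccc3)c(OCc3ccccc3)c1)O2
F2 | step 7 | 5-(benzyloxy)-2-{1-[(2R,3S)-3,5,7-tris(benzyloxy)-8-bromo-2-(3,4,5-tris(benzyloxy)phenyl)chroman-6-yl]ethenyl}phenol | C=C(c1ccc(OCc3ccccc3)cc1O)c1c(OCc3ccccc3)c(Br)c2c(c1OCc3ccccc3)C[C@H](OCc3ccccc3)[C@@H](c1cc(OCc3ccccc3)c(OCc3ccccc3)c(OCc3ccccc3)c1)O2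
F3 | step 7 | (E)-3-[3,4,5-tris(benzyloxy)phenyl]prop-2-en-1-ol | OC/C=C/c1cc(OCc2ccccc2)c(OCc2ccccc2)c(OCc2ccccc2)c1
F4 | step 7 | (E)-3-[3,4,5-tris(benzyloxy)phenyl]prop-2-en-1-yl methyl carbonate | COC(=O)OC/C=C/c1cc(OCc2ccccc2)c(OCc2ccccc2)c(OCc2ccccc2)c1
F5 | step 7 | (S)-1-[3,4,5-tris(benzyloxy)phenyl]prop-2-en-1-yl ether of phenol F2 | C=C[C@H](Oc1cc(OCc3ccccc3)ccc1C(=C)c1c(OCc3ccccc3)c(Br)c2c(c1OCc3ccccc3)C[C@H](OCc3ccccc3)[C@@H](c1cc(OCc3ccccc3)c(OCc3ccccc3)c(OCc3ccccc3)c1)O2)c1cc(OCc3ccccc3)c(OCc3ccccc3)c(OCc3ccccc3)c1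
F6 | step 7 | (S)-7-(benzyloxy)-4-[(2R,3S)-3,5,7-tris(benzyloxy)-8-bromo-2-(3,4,5-tris(benzyloxy)phenyl)chroman-6-yl]-2-[3,4,5-tris(benzyloxy)phenyl]-2H-chromene | O(Cc3ccccc3)c1ccc2c(c1)O[C@H](c1cc(OCc3ccccc3)c(OCc3ccccc3)c(OCc3ccccc3)c1)C=C2c1c(OCc3ccccc3)c(Br)c2c(c1OCc3ccccc3)C[C@H](OCc3ccccc3)[C@@H](c1cc(OCc3ccccc3)c(OCc3ccccc3)c(OCc3ccccc3)c1)O2
F7 | step 8 | 1-(chroman-3-yl)ethanol from 13 and MeMgBr, ring configuration as in 13, both carbinol epimers | O(Cc3ccccc3)c1ccc2c(c1)O[C@H](c1cc(OCc3ccccc3)c(OCc3ccccc3)c(OCc3ccccc3)c1)[C@@H](C(C)O)[C@@H]2c1c(OCc3ccccc3)c(Br)c2c(c1OCc3ccccc3)C[C@H](OCc3ccccc3)[C@@H](c1cc(OCc3ccccc3)c(OCc3ccccc3)c(OCc3ccccc3)c1)O2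
F8 | step 8 | 3-acetylchroman (methyl ketone) corresponding to 13 | O(Cc3ccccc3)c1ccc2c(c1)O[C@H](c1cc(OCc3ccccc3)c(OCc3ccccc3)c(OCc3ccccc3)c1)[C@@H](C(C)=O)[C@@H]2c1c(OCc3ccccc3)c(Br)c2c(c1OCc3ccccc3)C[C@H](OCc3ccccc3)[C@@H](c1cc(OCc3ccccc3)c(OCc3ccccc3)c(OCc3ccccc3)c1)O2
F9 | step 8 | chroman-3-yl acetate corresponding to 15 | O(Cc3ccccc3)c1ccc2c(c1)O[C@H](c1cc(OCc3ccccc3)c(OCc3ccccc3)c(OCc3ccccc3)c1)[C@@H](OC(C)=O)[C@@H]2c1c(OCc3ccccc3)c(Br)c2c(c1OCc3ccccc3)C[C@H](OCc3ccccc3)[C@@H](c1cc(OCc3ccccc3)c(OCc3ccccc3)c(OCc3ccccc3)c1)O2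
F10 | step 5 | (2R,3S)-3,5,7-tris(benzyloxy)-8-bromo-2-[3,4,5-tris(benzyloxy)phenyl]chroman-6-carbaldehyde | O=Cc1c(OCc3ccccc3)c(Br)c2c(c1OCc3ccccc3)C[C@H](OCc3ccccc3)[C@@H](c1cc(OCc3ccccc3)c(OCc3ccccc3)c(OCc3ccccc3)c1)O2
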